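The earlier runs and the new flask were computed with constants of no real substance, and the scatter is random.

A rate constant says how fast a curve rises, not how high it ends, so read the height first.

| flask | substrate | free catalyst | temperature | remark | time |
|---|---|---|---|---|---|
| elm | 10 mM | 2 mol% | 5 °C | run made earlier |  |
| birch | 16 mM | 2 mol% | 16 °C | run made earlier |  |
| larch | 21 mM | 4 mol% | 5 °C | run made earlier |  |
| autumn | 21 mM | 2 mol% |  | at 0 °C throughout | 30 h |
| spring | 21 mM | 2 mol% |  | at 20 °C until 5.0 h, from then on at 0 °C | 15 h |

- elm (time / h: product / %, substrate / %): 4.00: 10.1, 87.9; 10.0: 15.0, 83.6; 20.0: 15.9, 81.8; 30.0: 15.8, 82.4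
- birch (time / h: product / %, substrate / %): 2.00: 13.1, 86.0; 5.00: 15.7, 82.2; 10.0: 15.6, 83.1; 15.0: 14.8, 81.8
- larch (time / h: product / %, substrate / %): 3.00: 18.9, 77.4; 6.00: 27.1, 69.7; 12.0: 31.5, 64.4; 30.0: 31.2, 63.8

(each reading ± 0.5 percentage points)

- the winner by amount of product, in percent of the substrate charged; "neither" if no more than 2 percentage points parts them (autumn / spring / neither)
- how much product is there at the end, in percent of the substrate charged: autumn
- how much product is there at the end, in percent of the substrate charged: spring

- the earlier runs were read with a standard deviation of 0.5 percentage points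

Replace the flat end of the larch curve by the mean of its last two readings, and divide by the catalyst charged:

product per catalyst = mean late product / catalyst loading = 7.84

Call this the turnover budget, the partition ratio. Elm, charged with 10 mM, reads 7.92, and birch, charged with 16 mM at 16 °C, reads 7.68 over its last three readings. Elm still held 82.4 % of its substrate at 30.0 h, so count catalyst, not substrate. The mean carries a scatter of 0.35 points in larch, which is 0.18 points at the loading of the new flasks:

end product = budget × loading = 15.7 %

Now check that each flask has the time. Take, in elm and in birch, the part of the run's own late mean still unspent at the first reading: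

k = −ln(unspent part) / time

This gives 0.253 h⁻¹ for elm and 0.957 h⁻¹ for birch. Carrying the same factor per degree gives estimates of 0.139 h⁻¹ for autumn and 1.55 h⁻¹ for spring's warm stretch. By these estimates autumn ends with 1.56 % of its budget unspent, and spring reaches the change of temperature with 0.0428 %. My reckoning stays with 15.7 % for spring, and for autumn with that figure less its unspent part.

The forecast says neither, with autumn at 15.6 % (14.6 % to 16.6 %) and spring at 15.7 % (14.6 % to 16.8 %). Its ground reads: “the catalyst appears to die after a fixed number of turnovers”.

The flask gives autumn 16.1 % and spring 15.7 %, so the answer is neither: the gap of 0.40 points is less than the margin of 2 points.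

    substrate + free catalyst ⇌ catalyst intermediate A (K = 2200 L mol⁻¹, k = 30.0 L mol⁻¹ min⁻¹, Ea = 52.0 kJ mol⁻¹, ΔH = −20.0 kJ mol⁻¹)
    catalyst intermediate A ⇌ catalyst intermediate B (K = 99.0, k = 0.570 min⁻¹, Ea = 75.0 kJ mol⁻¹, ΔH = −23.0 kJ mol⁻¹)
    catalyst intermediate B → free catalyst + product (k = 0.700 min⁻¹, Ea = 78.0 kJ mol⁻¹)
    catalyst intermediate B → spent catalyst (k = 0.0890 min⁻¹, Ea = 79.0 kJ mol⁻¹)
    (constants at 20 °C)

In spring, catalyst intermediate B split at 0.444 h into product and spent catalyst at 7.9 to one. By 5.00 h spent catalyst stood at 99.9 % of the catalyst charged, with product at 15.7 % and substrate at 82.3 %. In autumn, spent catalyst stood at 92.6 % of the catalyst charged and product at 15.0 % after 15.0 h.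

Take the budget to a neighbour of spring charged with 8 mol% of free catalyst: 7.84 times that loading gives 62.7 %. The computed flask holds 62.8 % of product at 15.0 h.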